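- Substrate in the dusk run leaves by two flows, and their ratio is the quantity to watch: target against an unseen remainder, the part of the charge the readings no longer show.

| flask | substrate | remark | time |
|---|---|---|---|
| dusk | 1.7 M | run made earlier |  |
| alpha | 2.5 M |  | 1.5 h |
| theta | 0.40 M |  | 1.5 h |
| eta | 1.5 M |  | 1.5 h |
| gamma | 0.50 M |  | 1.5 h |
| epsilon | 1.0 M |  | 1.5 h |

- dusk (time / min: target / %, substrate / %): 10.0: 14.5, 70.6; 20.0: 20.4, 53.9; 30.0: 24.0, 44.3; 40.0: 25.8, 36.7; 50.0: 26.8, 32.6

(readings scatter by 0.5 percentage points)

- a species is counted by the substrate in it: one target counts as two

- all flasks from highest to lowest amount of target, in percent of the substrate charged, at 1.5 h (alpha / theta / eta / gamma / epsilon)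
- the amount of target, in percent of the substrate charged of the flask you put first, at 1.5 h
- the amount of target, in percent of the substrate charged of the flask you put last, at 1.5 h

- In the first interval of the dusk run, target gains 14.5% and the remainder 14.9%, a ratio reading 0.973 at a mean 85.3% of substrate.
- From 30.0 min to 50.0 min of the dusk run the ratio reads 0.315 at a mean 38.5%, so the reading is lower where less substrate stands.
- This reckoning therefore assumes that the ratio scales with the substrate concentration, and the first interval then reads the equal-share charge, the charge at which both flows start level: 1.49 M.
- The starting selectivity to target in this reckoning is charge/(charge + 1.49 M): 53.3% for dusk, 62.7% for alpha and 21.2% for theta, so it ranks the flasks by charge, alpha with the highest and theta with the lowest.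
- Dusk target gains 1 percentage point in its last interval, so this reckoning assumes a plateau and scales that last reading by starting selectivity to estimate each flask at 1.5 h: alpha 31.5%, theta 10.6%.
- The forecast gives the same order, alpha > eta > epsilon > gamma > theta, but 36.5% at the top and 9.1% at the bottom, holding that “Higher concentration favours target”.
- The flasks give alpha > eta > epsilon > gamma > theta, with alpha at 30.1% and theta at 12.7%, so theta stands 2 points above this reckoning.

    substrate ⇌ dormant form (K = 1.30, k = 0.0175 /min)
    2 substrate ⇌ target (K = 3.83 /M, k = 0.00618 /M/min)
    substrate + target → side product (k = 0.00716 /M/min)

- The neighbour of theta, charged with 0.68 M, is reckoned at a starting selectivity of 31.3%, which scales to an estimate of 15.8% of target.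
- That neighbour flask holds 18.2% of target at 1.50 h, 2.4 points above the estimate, beside 43.0% of dormant form.

Readings and results are simulated for substances that don't exist, and the scatter is random.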